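**Retrosynthetic overview** (isoflavone numbering: O1, C2, C3, C4, C4a, C5–C8, C8a; B ring C1′–C6′)

1. The strategy rests on ring A: C5–OMe, C6–prenyl and C7–OH stand in a row and the pyranone oxygen O1 sits on C8a, so one benzene ring carries three oxygens that must all differ.
2. C3–C1′ is cut by Suzuki–Miyaura coupling, giving 3-iodochromone 18 and the intact B-ring boronate 21.
3. Ring C (O1–C2 and the C3–I bond) comes from iodocyclisation of an enaminone of o-hydroxyacetophenone 16; its C4–C4a bond comes from ortho-lithiation between OMe and OMOM.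
4. Ring A is cut to cyclobutenone 3 and ynol ether 7 (Danheiser benzannulation): C6–C7 and C4a–C5 form by ketene–alkyne [2+2], C7–C8 re-forms by 6π closure; the ketene O becomes O7–H, the ynol ether O becomes O5–Me, the cyclobutenone O becomes MOM-masked O1.
5. Order of ring formation: A (step 4), then C (step 9); ring B is brought in whole (step 12).

Key step: step 4

Remark on the chemistry: the target has no stereocentre and no stereogenic double bond, so it is achiral and needs no enantiocontrol; the only stereocentre on the way (ring carbon of 9) is transient and racemic.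

**Route**

Step 1
Reactants: 1 3-ethoxycyclobut-2-en-1-one
Product: 2 cyclobutane-1,3-dione
Conditions: 1 M aq. HCl, THF, 0 °C → rt; concentrate below 25 °C, use crude at once
Reagents that add atoms: water, O
Why: Acid-catalysed hydrolysis of a vinylogous ester (addition of water at C3, loss of ethanol) should give the dione, which is a labile vinylogous acid and is therefore not stored.

Step 2
Reactants: 2 cyclobutane-1,3-dione
Product: 3 3-(methoxymethoxy)cyclobut-2-en-1-one
Conditions: MOMCl (1.1 equiv), i-Pr2NEt (1.2 equiv), CH2Cl2, −10 → 0 °C; rapid filtration through Et3N-deactivated silica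
Reagents that add atoms: chloromethyl methyl ether, COCCl
Why: O-alkylation of the ambident 1,3-dione enolate by the hard electrophile MOMCl (Williamson-type etherification, as with cyclohexane-1,3-dione) should give the vinylogous MOM ester.

Step 3
Reactants: 4 2-chloro-1,1-dimethoxyethane; 5 prenyl bromide (1-bromo-3-methylbut-2-ene)
Product: 7 1-methoxy-5-methylhex-4-en-1-yne, via lithium methoxyacetylide 6 (not isolated)
Conditions: LiNEt2 (3.0 equiv), THF, −78 → 0 °C; then 5 (1.1 equiv), DMPU, −78 °C → rt; distil under reduced pressure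
Reagents that add atoms: none
Why: Double β-elimination (MeOH, then HCl) and deprotonation give the lithium alkoxyacetylide, which should be alkylated by SN2 at the primary allylic carbon of 5, and exactly three equivalents of amide leave no free base to isomerise the skipped enyne.

Step 4
Reactants: 3 3-(methoxymethoxy)cyclobut-2-en-1-one; 7 1-methoxy-5-methylhex-4-en-1-yne
Product: 12 3-methoxy-5-(methoxymethoxy)-2-(3-methylbut-2-enyl)phenol, via vinylketene 8 (not isolated), via 4-vinylcyclobutenone 9 (not isolated), via dienylketene 10 (not isolated), via cyclohexa-2,4-dienone 11 (not isolated)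
Conditions: 7 (1.5 equiv), toluene (0.5 M), sealed tube, 80 °C then 110 °C; then K2CO3, MeOH, rt (work-up)
Reagents that add atoms: none
Why: Thermal 4π electrocyclic opening of 3 gives vinylketene 8, whose carbonyl carbon is attacked by the nucleophilic prenyl-bearing carbon of ynol ether 7 in a regioselective [2+2] cycloaddition (bonds C6–C7 and C4a–C5) to give 4-vinylcyclobutenone 9, which reopens (4π) to dienylketene 10. Thermal disrotatory 6π electrocyclisation of 10 re-forms C7–C8 and closes carbocyclic ring A as dienone 11, which enolises to phenol 12. This is the Danheiser benzannulation of a cyclobutenone with an alkoxyalkyne, run here with a 3-alkoxycyclobutenone so that a phloroglucinol rather than a resorcinol ether results. No stereocentre survives, since the ring carbon of 9 is transient and racemic. The only selectivity needed is the orientation of the [2+2], which the polarisation of the ynol ether secures, and a direct [4+2] of 8 across the same polarised triple bond would lead to the same arene. Excess 7 and the final mild methanolysis should deal with any aryl ester formed when the product phenol captures ketene.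

Step 5
Reactants: 12 3-methoxy-5-(methoxymethoxy)-2-(3-methylbut-2-enyl)phenol
Product: 13 [3-methoxy-5-(methoxymethoxy)-2-(3-methylbut-2-enyl)phenoxy]triisopropylsilane
Conditions: TIPSCl (1.3 equiv), imidazole (2.5 equiv), DMF, rt → 40 °C
Reagents that add atoms: triisopropylsilyl chloride, CC(C)[Si](Cl)(C(C)C)C(C)C
Why: Standard silylation of a phenol; the bulky, non-coordinating TIPS ether protects O7 and shields C8 against lithiation in the next step.

Step 6
Reactants: 13 [3-methoxy-5-(methoxymethoxy)-2-(3-methylbut-2-enyl)phenoxy]triisopropylsilane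
Product: 15 1-[2-methoxy-6-(methoxymethoxy)-3-(3-methylbut-2-enyl)-4-(triisopropylsilyloxy)phenyl]ethanone, via aryllithium 14 (not isolated)
Conditions: n-BuLi (1.15 equiv), THF, 0 °C, 1 h; then MeC(O)N(OMe)Me (1.5 equiv), −78 → 0 °C; aq. NH4Cl
Reagents that add atoms: N-methoxy-N-methylacetamide, CC(=O)N(C)OC
Why: Directed ortho-metalation should occur at C4a, the only ring C–H flanked by two coordinating oxygens (OMe and OMOM, the other MOM-ortho site being blocked by OTIPS), and the Weinreb ketone synthesis then gives the methyl ketone because the chelated tetrahedral adduct prevents over-addition and proton transfer.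

Step 7
Reactants: 15 1-[2-methoxy-6-(methoxymethoxy)-3-(3-methylbut-2-enyl)-4-(triisopropylsilyloxy)phenyl]ethanone
Product: 16 1-[6-hydroxy-2-methoxy-3-(3-methylbut-2-enyl)-4-(triisopropylsilyloxy)phenyl]ethanone
Conditions: HCl (1.25 M in MeOH, 3 equiv), MeOH/THF, 0 °C → rt
Reagents that add atoms: none
Why: Acid-catalysed acetal cleavage of the MOM ether ortho to the carbonyl is fast under conditions that the aryl TIPS ether, the methyl ether and the prenyl olefin should tolerate, and the freed C8a–OH is not ortho to the prenyl group and cannot cyclise onto it.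

Step 8
Reactants: 16 1-[6-hydroxy-2-methoxy-3-(3-methylbut-2-enyl)-4-(triisopropylsilyloxy)phenyl]ethanone
Product: 17 (E)-3-(dimethylamino)-1-[6-hydroxy-2-methoxy-3-(3-methylbut-2-enyl)-4-(triisopropylsilyloxy)phenyl]prop-2-en-1-one
Conditions: DMF-DMA (3 equiv), toluene, 85 °C; concentrate, use crude
Reagents that add atoms: N,N-dimethylformamide dimethyl acetal, COC(OC)N(C)C
Why: Condensation of the methyl ketone with the amide acetal (enaminone formation) supplies C2, while the hydrogen-bonded ortho-OH stays free below the temperature at which the reagent methylates phenols.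

Step 9
Reactants: 17 (E)-3-(dimethylamino)-1-[6-hydroxy-2-methoxy-3-(3-methylbut-2-enyl)-4-(triisopropylsilyloxy)phenyl]prop-2-en-1-one
Product: 18 3-iodo-5-methoxy-6-(3-methylbut-2-enyl)-7-(triisopropylsilyloxy)chromen-4-one
Conditions: I2 (1.1 equiv), CHCl3, 0 °C → rt; aq. Na2S2O3
Reagents that add atoms: iodine, II
Why: Iodocyclisation of an o-hydroxyaryl enaminone: α-iodination gives an iminium ion that the phenol closes onto (6-exo-trig) with loss of dimethylamine, forming ring C, and the enaminone carbon is far more nucleophilic than the prenyl olefin, so a small excess of iodine in an aprotic solvent should be chemoselective.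

Step 10
Reactants: 19 4-bromoresorcinol (4-bromobenzene-1,3-diol)
Product: 20 1-bromo-2,4-bis(triisopropylsilyloxy)benzene
Conditions: TIPSCl (2.4 equiv), imidazole (5 equiv), DMF, 40 °C
Reagents that add atoms: triisopropylsilyl chloride, CC(C)[Si](Cl)(C(C)C)C(C)C
Why: Standard bis-silylation of a resorcinol, putting on the B ring the same fluoride-labile group as on O7 so that one reagent finishes the synthesis.

Step 11
Reactants: 20 1-bromo-2,4-bis(triisopropylsilyloxy)benzene
Product: 21 2-[2,4-bis(triisopropylsilyloxy)phenyl]-4,4,5,5-tetramethyl-1,3,2-dioxaborolane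
Conditions: B2pin2 (1.2 equiv), Pd(dppf)Cl2 (5 mol %), KOAc (3 equiv), 1,4-dioxane, 90 °C
Reagents that add atoms: bis(pinacolato)diboron, CC1(C)OB(OC1(C)C)B1OC(C)(C)C(C)(C)O1
Why: Miyaura borylation of the aryl bromide avoids an ortho-lithiated aryl silyl ether, which would be prone to O→C silyl migration.

Step 12
Reactants: 18 3-iodo-5-methoxy-6-(3-methylbut-2-enyl)-7-(triisopropylsilyloxy)chromen-4-one; 21 2-[2,4-bis(triisopropylsilyloxy)phenyl]-4,4,5,5-tetramethyl-1,3,2-dioxaborolane
Product: 22 3-[2,4-bis(triisopropylsilyloxy)phenyl]-5-methoxy-6-(3-methylbut-2-enyl)-7-(triisopropylsilyloxy)chromen-4-one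
Conditions: SPhos Pd G2 (5 mol %), K3PO4 (3 equiv), toluene/H2O (10:1), 60 °C
Reagents that add atoms: none
Why: Suzuki–Miyaura coupling of a 3-iodochromone with an ortho-oxygenated arylboronate is the standard C3–C1′ bond formation of isoflavones, a biarylphosphine ligand should cope with the ortho-silyloxy group, and any partial loss of the activated 7-O-silyl group would be made good by step 13.

Step 13
Reactants: 22 3-[2,4-bis(triisopropylsilyloxy)phenyl]-5-methoxy-6-(3-methylbut-2-enyl)-7-(triisopropylsilyloxy)chromen-4-one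
Product: 23 3-(2,4-dihydroxyphenyl)-7-hydroxy-5-methoxy-6-(3-methylbut-2-enyl)chromen-4-one
Conditions: TBAF (3.5 equiv), AcOH (3.5 equiv), THF, 0 °C → rt
Reagents that add atoms: none
Why: Fluoride-mediated cleavage of the three aryl silyl ethers under acetic acid buffering should free O7, O2′ and O4′ without acid (no cyclisation of the 7-OH onto the prenyl group) and without base strong enough to open the pyranone.

**Compound list**

1 | 3-ethoxycyclobut-2-en-1-one | CCOC1=CC(=O)C1 | starting material
2 | cyclobutane-1,3-dione | O=C1CC(=O)C1 | intermediate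
3 | 3-(methoxymethoxy)cyclobut-2-en-1-one | COCOC1=CC(=O)C1 | intermediate
4 | 2-chloro-1,1-dimethoxyethane | COC(CCl)OC | starting material
5 | prenyl bromide (1-bromo-3-methylbut-2-ene) | CC(C)=CCBr | starting material
6 | lithium methoxyacetylide | [Li]C#COC | intermediate (not isolated)
7 | 1-methoxy-5-methylhex-4-en-1-yne | COC#CCC=C(C)C | intermediate
8 | 3-(methoxymethoxy)buta-1,3-dien-1-one (vinylketene) | COCOC(=C)C=C=O | intermediate (not isolated)
9 | 3-methoxy-4-[1-(methoxymethoxy)ethenyl]-2-(3-methylbut-2-enyl)cyclobut-2-en-1-one (racemic) | COCOC(=C)C1C(OC)=C(CC=C(C)C)C1=O | intermediate (not isolated)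
10 | (3E)-3-methoxy-5-(methoxymethoxy)-2-(3-methylbut-2-enyl)hexa-1,3,5-trien-1-one (dienylketene, ketene and vinyl termini cis) | O=C=C(CC=C(C)C)/C(OC)=C\C(OCOC)=C | intermediate (not isolated)
11 | 3-methoxy-5-(methoxymethoxy)-2-(3-methylbut-2-enyl)cyclohexa-2,4-dien-1-one | O=C1CC(OCOC)=CC(OC)=C1CC=C(C)C | intermediate (not isolated)
12 | 3-methoxy-5-(methoxymethoxy)-2-(3-methylbut-2-enyl)phenol | COCOc1cc(O)c(CC=C(C)C)c(OC)c1 | intermediate
13 | [3-methoxy-5-(methoxymethoxy)-2-(3-methylbut-2-enyl)phenoxy]triisopropylsilane | COCOc1cc(O[Si](C(C)C)(C(C)C)C(C)C)c(CC=C(C)C)c(OC)c1 | intermediate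
14 | [2-methoxy-6-(methoxymethoxy)-3-(3-methylbut-2-enyl)-4-(triisopropylsilyloxy)phenyl]lithium | [Li]c1c(OCOC)cc(O[Si](C(C)C)(C(C)C)C(C)C)c(CC=C(C)C)c1OC | intermediate (not isolated)
15 | 1-[2-methoxy-6-(methoxymethoxy)-3-(3-methylbut-2-enyl)-4-(triisopropylsilyloxy)phenyl]ethanone | CC(=O)c1c(OCOC)cc(O[Si](C(C)C)(C(C)C)C(C)C)c(CC=C(C)C)c1OC | intermediate
16 | 1-[6-hydroxy-2-methoxy-3-(3-methylbut-2-enyl)-4-(triisopropylsilyloxy)phenyl]ethanone | CC(=O)c1c(O)cc(O[Si](C(C)C)(C(C)C)C(C)C)c(CC=C(C)C)c1OC | intermediate
17 | (E)-3-(dimethylamino)-1-[6-hydroxy-2-methoxy-3-(3-methylbut-2-enyl)-4-(triisopropylsilyloxy)phenyl]prop-2-en-1-one | CN(C)/C=C/C(=O)c1c(O)cc(O[Si](C(C)C)(C(C)C)C(C)C)c(CC=C(C)C)c1OC | intermediate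
18 | 3-iodo-5-methoxy-6-(3-methylbut-2-enyl)-7-(triisopropylsilyloxy)chromen-4-one | COc1c(CC=C(C)C)c(O[Si](C(C)C)(C(C)C)C(C)C)cc2occ(I)c(=O)c12 | intermediate
19 | 4-bromoresorcinol (4-bromobenzene-1,3-diol) | Oc1ccc(Br)c(O)c1 | starting material
20 | 1-bromo-2,4-bis(triisopropylsilyloxy)benzene | Brc1ccc(O[Si](C(C)C)(C(C)C)C(C)C)cc1O[Si](C(C)C)(C(C)C)C(C)C | intermediate
21 | 2-[2,4-bis(triisopropylsilyloxy)phenyl]-4,4,5,5-tetramethyl-1,3,2-dioxaborolane | CC1(C)OB(OC1(C)C)c1ccc(O[Si](C(C)C)(C(C)C)C(C)C)cc1O[Si](C(C)C)(C(C)C)C(C)C | intermediate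
22 | 3-[2,4-bis(triisopropylsilyloxy)phenyl]-5-methoxy-6-(3-methylbut-2-enyl)-7-(triisopropylsilyloxy)chromen-4-one | COc1c(CC=C(C)C)c(O[Si](C(C)C)(C(C)C)C(C)C)cc2occ(-c3ccc(O[Si](C(C)C)(C(C)C)C(C)C)cc3O[Si](C(C)C)(C(C)C)C(C)C)c(=O)c12 | intermediate
23 | 3-(2,4-dihydroxyphenyl)-7-hydroxy-5-methoxy-6-(3-methylbut-2-enyl)chromen-4-one | COc1c(CC=C(C)C)c(O)cc2occ(-c3ccc(O)cc3O)c(=O)c12 | target

**Step count**

Total: 13 steps. Longest linear sequence: 10 steps (1, 2, 4, 5, 6, 7, 8, 9, 12, 13).

**Steps most likely to fail**

Step 4 (key step). The vinylogous-ester resonance of 3 may slow the ring opening so much that the temperature needed is one at which ynol ether 7 oligomerises or is hydrated. The ketene intermediates may also be drained by the product phenol or by traces of water, and the vinylogous acetal may lose its MOM group on prolonged heating. The fallback gives up the cyclobutenone and builds the same arene by classical directed metalation. It sets out from prenyl bromide 5 and commercial 3,5-dimethoxyphenol (COc1cc(O)cc(OC)c1) and comes back to the route at 12. Silylation (TIPSCl, imidazole, DMF) gives (3,5-dimethoxyphenoxy)triisopropylsilane F1. Lithiation between the two methoxy groups (n-BuLi, THF, 0 °C; the positions next to OTIPS are shielded) and alkylation with 5 (CuBr·SMe2 cat., −78 → 0 °C) gives [3,5-dimethoxy-4-(3-methylbut-2-enyl)phenoxy]triisopropylsilane F2. TBAF in THF frees 3,5-dimethoxy-4-(3-methylbut-2-enyl)phenol F3, and MOMCl/i-Pr2NEt gives the symmetric 1,3-dimethoxy-5-(methoxymethoxy)-2-(3-methylbut-2-enyl)benzene F4. Removal of one of the two equivalent methyl groups with NaSEt in DMF at 120 °C stops at the phenoxide and should give 12.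

Step 9. Electrophilic iodine may be diverted to the prenyl olefin (iodonium formation and follow-up addition) or to C8 of the still electron-rich phenol ring before the pyranone closes. The fallback avoids electrophilic halogen and attaches the B ring before ring C is closed. It sets out from 15 and 20 and comes back at 22. Pd-catalysed α-arylation of methyl ketone 15 with bromide 20 (Pd2(dba)3, XPhos, K3PO4, toluene, 90 °C) gives 2-[2,4-bis(triisopropylsilyloxy)phenyl]-1-[2-methoxy-6-(methoxymethoxy)-3-(3-methylbut-2-enyl)-4-(triisopropylsilyloxy)phenyl]ethanone F5. Methanolic HCl at room temperature removes the MOM group to give 2-[2,4-bis(triisopropylsilyloxy)phenyl]-1-[6-hydroxy-2-methoxy-3-(3-methylbut-2-enyl)-4-(triisopropylsilyloxy)phenyl]ethanone F6. Heating F6 with DMF-DMA in toluene at 90 °C closes the pyranone through the enaminone and should give 22.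

Step 3. The lithium alkoxyacetylide is a weak nucleophile, attack at the tertiary end of the allyl system (SN2′) and base-induced propargyl–allenyl isomerisation of the skipped enyne may compete, and the volatile, acid-labile product may be lost on isolation. The fallback forms the prenyl–alkyne bond first and uses a silyl ynol ether in the same benzannulation. It sets out from 5 and 3 and comes back at 13. Copper-catalysed coupling of ethynylmagnesium bromide with 5 (CuCl cat., THF, 0 °C → rt) gives 5-methylhex-4-en-1-yne F7. Deprotonation (n-BuLi, −78 °C), oxidation of the acetylide with lithium tert-butyl peroxide to the ynolate and O-silylation with TIPSOTf give triisopropyl[(5-methylhex-4-en-1-yn-1-yl)oxy]silane F8. Heating F8 with 3 in toluene (80 → 110 °C) should give, by the same cascade and with the same orientation, 5-(methoxymethoxy)-2-(3-methylbut-2-enyl)-3-(triisopropylsilyloxy)phenol F9, in which the alkyne oxygen already carries the O7 silyl group. Methylation of the free phenol (MeI, K2CO3, acetone) gives 13, so the silylation of step 5 is not needed.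

**Further compounds**

F1 | step 4 | (3,5-dimethoxyphenoxy)triisopropylsilane | COc1cc(OC)cc(O[Si](C(C)C)(C(C)C)C(C)C)c1
F2 | step 4 | [3,5-dimethoxy-4-(3-methylbut-2-enyl)phenoxy]triisopropylsilane | COc1cc(O[Si](C(C)C)(C(C)C)C(C)C)cc(OC)c1CC=C(C)C
F3 | step 4 | 3,5-dimethoxy-4-(3-methylbut-2-enyl)phenol | COc1cc(O)cc(OC)c1CC=C(C)C
F4 | step 4 | 1,3-dimethoxy-5-(methoxymethoxy)-2-(3-methylbut-2-enyl)benzene | COCOc1cc(OC)c(CC=C(C)C)c(OC)c1
F5 | step 9 | 2-[2,4-bis(triisopropylsilyloxy)phenyl]-1-[2-methoxy-6-(methoxymethoxy)-3-(3-methylbut-2-enyl)-4-(triisopropylsilyloxy)phenyl]ethanone | COCOc1cc(O[Si](C(C)C)(C(C)C)C(C)C)c(CC=C(C)C)c(OC)c1C(=O)Cc1ccc(O[Si](C(C)C)(C(C)C)C(C)C)cc1O[Si](C(C)C)(C(C)C)C(C)C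
F6 | step 9 | 2-[2,4-bis(triisopropylsilyloxy)phenyl]-1-[6-hydroxy-2-methoxy-3-(3-methylbut-2-enyl)-4-(triisopropylsilyloxy)phenyl]ethanone | Oc1cc(O[Si](C(C)C)(C(C)C)C(C)C)c(CC=C(C)C)c(OC)c1C(=O)Cc1ccc(O[Si](C(C)C)(C(C)C)C(C)C)cc1O[Si](C(C)C)(C(C)C)C(C)C
F7 | step 3 | 5-methylhex-4-en-1-yne | C#CCC=C(C)C
F8 | step 3 | triisopropyl[(5-methylhex-4-en-1-yn-1-yl)oxy]silane | CC(C)=CCC#CO[Si](C(C)C)(C(C)C)C(C)C
F9 | step 3 | 5-(methoxymethoxy)-2-(3-methylbut-2-enyl)-3-(triisopropylsilyloxy)phenol | COCOc1cc(O)c(CC=C(C)C)c(O[Si](C(C)C)(C(C)C)C(C)C)c1
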